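A direct plan would start at the phloroglucinol end. Ring A would be condensed from a malonate and an acetonedicarboxylate on the oxygen of a protected ring B phenol, giving the A–B phenol A1. The chain would then grow one ring at a time by Ullmann etherification with the bromobenzaldehydes A2 and A3, each followed by a Dakin oxidation, up to the hexadeca-O-benzyl ether A4 and a final hydrogenolysis.
Its weakest points would be:
- The run-up to A1: about ten operations (allyl on and off, half-saponification, acid chloride, Claisen–Dieckmann, decarboxylation, acetylation, re-benzylation) that build one plain 2-aryloxyphloroglucinol ring.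
- Every Ullmann coupling would use a phenol flanked by two oxygen substituents. The coupling with the ortho-substituted bromide A3, which sets the vicinal bis(aryloxy) pattern of ring D, would meet the hardest bond with the least reliable reaction on a late trimer.
- Strict linearity: more than twenty steps in one line, two per ring, plus a capping benzylation that builds nothing.

**Retrosynthetic overview**
Rings are lettered A (2,4,6-trihydroxyphenyl end) to F (3,4,5-trihydroxyphenyl end). In rings B and D, C1 carries the ether to ring A or C and C2 the ether to ring C or E; C3–C5 carry OH and C6 carries H.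
Rings B and D, the two benzene rings with oxygen on C1–C5, would be built, not bought: each is cut at C4–C5 and C1–C6 into a squaric acid C4 unit and a 1-alkoxyvinyl C2 unit (Moore ring expansion).
The ethers E1–O–D2 and C1–O–B2 would thus be formed as squarate esters and not by arylation, and each ring expansion would free exactly one phenol (D1–OH, B1–OH) for the next link.
Rings F, E, C and A would come from two benzaldehydes; the links F–E, D–C and B–A would be made by O-arylation with one aldehyde-activated bromide, followed by Dakin oxidation.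
Ring D would close first, then ring B. The design needs no malonate-built phloroglucinol, no allyl detour, no capping step and no arylation of a doubly flanked phenol.

Key step: step 12

Assumption: in the mixed aryl benzyl squarate, the carbonyl group conjugated with the aryloxy group (the weaker donor) is taken to be the more electrophilic one, as in other unsymmetrical squaric acid derivatives.
Assumption: the vinyllithium 17 would not be stored; the lithiation of step 10 would be run on fresh 10 directly before each of the two additions (steps 11 and 16), whereas one batch of the ester chloride 15 would serve both esterifications (steps 9 and 15).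

Step 1
Reactants: 1 3,4,5-trihydroxybenzaldehyde
Product: 2 3,4,5-tris(benzyloxy)benzaldehyde
Conditions: BnBr (3.6 equiv), K2CO3, DMF, 60 °C, argon
Reagents that add atoms: benzyl bromide, BrCc1ccccc1
Why: Williamson etherification of the three phenoxides, run under argon because the pyrogallol unit is oxidised by air in base.

Step 2
Reactants: 2 3,4,5-tris(benzyloxy)benzaldehyde
Product: 4 3,4,5-tris(benzyloxy)phenol, via aryl formate 3 (not isolated)
Conditions: mCPBA (1.2 equiv), CH2Cl2, 0 °C to rt; then K2CO3 (cat.), MeOH, rt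
Reagents that add atoms: 3-chloroperoxybenzoic acid, OOC(=O)c1cccc(Cl)c1
Why: Dakin-type Baeyer–Villiger oxidation in which the 3,4,5-trialkoxyphenyl group migrates in preference to hydride, followed by methanolysis of the formate to the ring F phenol.

Step 3
Reactants: 5 4-bromo-3,5-dimethoxybenzaldehyde
Product: 6 4-bromo-3,5-dihydroxybenzaldehyde
Conditions: BBr3 (3 equiv), CH2Cl2, −78 °C to rt; then H2O, 0 °C
Reagents that add atoms: none
Why: Lewis acid demethylation of the two aryl methyl ethers, in which the aryl bromide is inert and the aldehyde is only complexed and set free again on hydrolysis.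

Step 4
Reactants: 6 4-bromo-3,5-dihydroxybenzaldehyde
Product: 7 3,5-bis(benzyloxy)-4-bromobenzaldehyde
Conditions: BnBr (2.4 equiv), K2CO3, DMF, 50 °C
Reagents that add atoms: benzyl bromide, BrCc1ccccc1
Why: Williamson etherification of both phenols, giving the one electrophile that supplies rings E, C and A.

Step 5
Reactants: 8 tetrahydrofuran
Product: 10 (methoxymethoxy)ethene, via lithium ethenolate 9 (not isolated)
Conditions: n-BuLi, THF (reactant and solvent), 35 °C; then MOMCl, DMPU, −78 °C to rt; co-distilled with THF from CaH2 and used as a THF solution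
Reagents that add atoms: chloromethyl methyl ether, COCCl
Why: cycloreversion of 2-lithiotetrahydrofuran gives ethene and the lithium enolate of acetaldehyde, which the hard electrophile chloromethyl methyl ether alkylates on oxygen (enolate O-alkylation).

Step 6
Reactants: 4 3,4,5-tris(benzyloxy)phenol; 7 3,5-bis(benzyloxy)-4-bromobenzaldehyde
Product: 11 3,5-bis(benzyloxy)-4-[3,4,5-tris(benzyloxy)phenoxy]benzaldehyde
Conditions: CuI (20 mol%), picolinic acid (40 mol%), K3PO4, DMSO, 100 °C, argon
Reagents that add atoms: none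
Why: Ullmann-type O-arylation of a phenol with both ortho positions free by a bromide that is flanked by two benzyloxy groups but activated by its para formyl group.

Step 7
Reactants: 11 3,5-bis(benzyloxy)-4-[3,4,5-tris(benzyloxy)phenoxy]benzaldehyde
Product: 13 3,5-bis(benzyloxy)-4-[3,4,5-tris(benzyloxy)phenoxy]phenol, via aryl formate 12 (not isolated)
Conditions: mCPBA (1.2 equiv), NaHCO3, CH2Cl2, 0 °C to rt; then K2CO3 (cat.), MeOH/THF, rt
Reagents that add atoms: 3-chloroperoxybenzoic acid, OOC(=O)c1cccc(Cl)c1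
Why: Dakin-type Baeyer–Villiger oxidation in which the 4-aryloxy-3,5-dialkoxyphenyl group migrates as in step 2, freeing E1–OH, a phenol with no ortho substituent.

Step 8
Reactants: 14 3,4-dichlorocyclobut-3-ene-1,2-dione (squaric acid dichloride)
Product: 15 3-(benzyloxy)-4-chlorocyclobut-3-ene-1,2-dione
Conditions: BnOH (1.0 equiv), CH2Cl2, −20 °C to rt, argon purge; evaporated under argon and kept as a CH2Cl2 stock solution at −20 °C
Reagents that add atoms: benzyl alcohol, OCc1ccccc1
Why: addition–elimination at the vinylogous acid chloride without base, in which the first benzyloxy group, a vinylogous ester donor, deactivates the remaining chloride towards a second alcoholysis, so the mono ester chloride can be made once and used for both squarate esterifications.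

Step 9
Reactants: 15 3-(benzyloxy)-4-chlorocyclobut-3-ene-1,2-dione; 13 3,5-bis(benzyloxy)-4-[3,4,5-tris(benzyloxy)phenoxy]phenol
Product: 16 3-(benzyloxy)-4-{3,5-bis(benzyloxy)-4-[3,4,5-tris(benzyloxy)phenoxy]phenoxy}cyclobut-3-ene-1,2-dione
Conditions: 15 (1.2 equiv), iPr2NEt (1.3 equiv), CH2Cl2, −20 to 0 °C, argon
Reagents that add atoms: none
Why: addition–elimination of the phenoxide at the chloride-bearing carbon of the vinylogous acid chloride, where chloride leaves far more readily than benzyloxide, so the E1–O–D2 ether is made as a squarate ester.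

Step 10
Reactants: 10 (methoxymethoxy)ethene
Product: 17 1-(methoxymethoxy)ethenyllithium (THF solution)
Conditions: s-BuLi (0.9 equiv), THF, −78 °C, 30 min; the cold solution is used at once
Reagents that add atoms: sec-butyllithium, [Li]C(C)CC
Why: kinetic α-lithiation of the enol ether, directed and stabilised by chelation of lithium to the methoxymethyl oxygens; the slight deficit of base leaves no free alkyllithium that could attack the squarate.

Step 11
Reactants: 16 mixed aryl benzyl squarate; 17 1-(methoxymethoxy)ethenyllithium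
Product: 19 rac-2-(aryloxy)-3-(benzyloxy)-4-(methoxymethoxy)-4-[1-(methoxymethoxy)ethenyl]cyclobut-2-en-1-one in which the aryloxy group is the oxygen of phenol 13, via lithium alkoxide 18 (not isolated)
Conditions: 17 (1.15 equiv, THF solution) added to 16, THF, −78 °C; then MOMCl (3 equiv), DMPU, −78 to 0 °C; aq. NaHCO3
Reagents that add atoms: chloromethyl methyl ether, COCCl
Why: regioselective 1,2-addition of the α-alkoxyvinyllithium to the squarate carbonyl that is conjugated with the weaker aryloxy donor and next to the smaller benzyloxy-bearing carbon, with O-alkylation of the lithium alkoxide in the same flask; the new quaternary centre C4 is racemic and is destroyed in step 12.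

Step 12
Reactants: 19 rac-4-alkenyl-4-alkoxycyclobutenone
Product: 22 3-(benzyloxy)-4,5-bis(methoxymethoxy)-2-{3,5-bis(benzyloxy)-4-[3,4,5-tris(benzyloxy)phenoxy]phenoxy}phenol (rings F–E–D phenol), via dienylketene 20 (not isolated), via cyclohexadienone 21 (not isolated)
Conditions: toluene (0.02 M, degassed), 110 °C, argon
Reagents that add atoms: none
Why: Moore rearrangement, whose closest precedent is the thermal conversion of squarate-derived 4-alkenyl-4-oxy-2,3-dialkoxycyclobutenones, including those made from α-alkoxyvinyllithiums, into mono-protected hydroquinones. Conrotatory 4π electrocyclic opening of the C1–C4 bond gives dienylketene 20; the oxygen donor at C4 rotates outward, so the 1-(methoxymethoxy)vinyl group turns inward, cis to the ketene. Ring D is then closed by a 6π electrocyclisation (six-membered carbocycle, new bond between the ketene carbon and the vinyl CH2, the D1–D6 bond) to cyclohexadienone 21, which tautomerises to the phenol. No stereocentre is formed and the racemic centre of 19 is lost on aromatisation. The step needs only this torquoselectivity, which the C4 oxygen substituent secures; the placement of OAr next to the new OH was fixed in step 11, and the MOM cap on the C4 oxygen blocks lactonisation of a free hydroxyl onto the ketene. Ring D thus takes D1–D4 from squaric acid and D5–D6 from the vinyl ether, and its only free hydroxyl, D1–OH, is the one needed for the next ether.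

Step 13
Reactants: 22 rings F–E–D phenol; 7 3,5-bis(benzyloxy)-4-bromobenzaldehyde
Product: 23 3,5-bis(benzyloxy)-4-(aryloxy)benzaldehyde in which the aryloxy group is the oxygen of phenol 22 (rings F–C aldehyde)
Conditions: CuI (20 mol%), picolinic acid (40 mol%), K3PO4, DMSO, 110 °C, argon
Reagents that add atoms: none
Why: Ullmann-type O-arylation of a phenol that keeps one free ortho position (D6–H) by the para-formyl-activated bromide, forming the D1–O–C4 ether with the oxygen of ring D.

Step 14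
Reactants: 23 rings F–C aldehyde
Product: 25 3,5-bis(benzyloxy)-4-(aryloxy)phenol in which the aryloxy group is the oxygen of phenol 22 (rings F–C phenol), via aryl formate 24 (not isolated)
Conditions: mCPBA (1.2 equiv), NaHCO3, CH2Cl2, 0 °C to rt; then K2CO3 (cat.), MeOH/THF, rt
Reagents that add atoms: 3-chloroperoxybenzoic acid, OOC(=O)c1cccc(Cl)c1
Why: Dakin-type Baeyer–Villiger oxidation as in step 7, freeing C1–OH of ring C, the only phenol of the tetramer.

Step 15
Reactants: 15 3-(benzyloxy)-4-chlorocyclobut-3-ene-1,2-dione; 25 rings F–C phenol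
Product: 26 3-(benzyloxy)-4-(aryloxy)cyclobut-3-ene-1,2-dione in which the aryloxy group is the oxygen of phenol 25
Conditions: 15 (1.2 equiv, from the batch of step 8), iPr2NEt (1.3 equiv), CH2Cl2, −20 to 0 °C, argon
Reagents that add atoms: none
Why: the same addition–elimination at the ester chloride as in step 9, forming the C1–O–B2 ether as a squarate ester.

Step 16
Reactants: 26 mixed aryl benzyl squarate of the tetramer; 17 1-(methoxymethoxy)ethenyllithium
Product: 28 rac-2-(aryloxy)-3-(benzyloxy)-4-(methoxymethoxy)-4-[1-(methoxymethoxy)ethenyl]cyclobut-2-en-1-one in which the aryloxy group is the oxygen of phenol 25, via lithium alkoxide 27 (not isolated)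
Conditions: 17 (1.15 equiv, THF solution) added to 26, THF, −78 °C; then MOMCl (3 equiv), DMPU, −78 to 0 °C; aq. NaHCO3
Reagents that add atoms: chloromethyl methyl ether, COCCl
Why: the same regioselective carbonyl addition to an unsymmetrical squarate and O-alkylation as in step 11; the racemic quaternary centre is again lost in the next step.

Step 17
Reactants: 28 rac-4-alkenyl-4-alkoxycyclobutenone of the tetramer
Product: 31 3-(benzyloxy)-4,5-bis(methoxymethoxy)-2-(aryloxy)phenol in which the aryloxy group is the oxygen of phenol 25 (rings F–B phenol), via dienylketene 29 (not isolated), via cyclohexadienone 30 (not isolated)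
Conditions: toluene (0.02 M, degassed), 110 °C, argon
Reagents that add atoms: none
Why: second Moore rearrangement (4π ring opening, 6π electrocyclisation, tautomerisation) as in step 12, which builds ring B with the C–B ether and three protected oxygens in place and frees B1–OH; no stereocentre remains.

Step 18
Reactants: 31 rings F–B phenol; 7 3,5-bis(benzyloxy)-4-bromobenzaldehyde
Product: 32 3,5-bis(benzyloxy)-4-(aryloxy)benzaldehyde in which the aryloxy group is the oxygen of phenol 31 (rings F–A aldehyde)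
Conditions: CuI (20 mol%), picolinic acid (40 mol%), K3PO4, DMSO, 110 °C, argon
Reagents that add atoms: none
Why: Ullmann-type O-arylation as in step 13, with the same steric and electronic situation at both reacting centres.

Step 19
Reactants: 32 rings F–A aldehyde
Product: 34 3,5-bis(benzyloxy)-4-(aryloxy)phenol in which the aryloxy group is the oxygen of phenol 31 (protected hexamer), via aryl formate 33 (not isolated)
Conditions: mCPBA (1.2 equiv), NaHCO3, CH2Cl2, 0 °C to rt; then K2CO3 (cat.), MeOH/THF, rt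
Reagents that add atoms: 3-chloroperoxybenzoic acid, OOC(=O)c1cccc(Cl)c1
Why: Dakin-type Baeyer–Villiger oxidation as in steps 7 and 14, turning the last formyl group into the para hydroxyl of ring A.

Step 20
Reactants: 34 protected hexamer
Product: 36 CNP0218077.0, via undeca-O-benzyl pentaol 35 (not isolated)
Conditions: HCl (0.5 M), MeOH/THF, 45 °C, argon; then Pd(OH)2/C, H2 (1 atm), rt; filtered and concentrated under argon
Reagents that add atoms: none
Why: acid-catalysed acetal exchange removes the four aryl methoxymethyl ethers and hydrogenolysis in the same flask then cleaves the eleven benzyl ethers, while the diaryl ethers are inert and the achiral product needs no stereocontrol.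

## Compound list

1 | 3,4,5-trihydroxybenzaldehyde | O=Cc1cc(O)c(O)c(O)c1 | starting material
2 | 3,4,5-tris(benzyloxy)benzaldehyde | O=Cc1cc(OCc9ccccc9)c(OCc9ccccc9)c(OCc9ccccc9)c1 | intermediate
3 | 3,4,5-tris(benzyloxy)phenyl formate | O=COc1cc(OCc9ccccc9)c(OCc9ccccc9)c(OCc9ccccc9)c1 | intermediate (not isolated)
4 | 3,4,5-tris(benzyloxy)phenol (ring F) | Oc1cc(OCc9ccccc9)c(OCc9ccccc9)c(OCc9ccccc9)c1 | intermediate
5 | 4-bromo-3,5-dimethoxybenzaldehyde | COc1cc(C=O)cc(OC)c1Br | starting material
6 | 4-bromo-3,5-dihydroxybenzaldehyde | Oc1cc(C=O)cc(O)c1Br | intermediate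
7 | 3,5-bis(benzyloxy)-4-bromobenzaldehyde | O=Cc1cc(OCc9ccccc9)c(Br)c(OCc9ccccc9)c1 | intermediate
8 | tetrahydrofuran | C1CCOC1 | starting material
9 | lithium ethenolate | [Li+].[O-]C=C | intermediate (not isolated)
10 | (methoxymethoxy)ethene (methoxymethyl vinyl ether) | C=COCOC | intermediate
11 | 3,5-bis(benzyloxy)-4-[3,4,5-tris(benzyloxy)phenoxy]benzaldehyde (rings F–E aldehyde) | O=Cc3cc(OCc9ccccc9)c(Oc2cc(OCc9ccccc9)c(OCc9ccccc9)c(OCc9ccccc9)c2)c(OCc9ccccc9)c3 | intermediate
12 | 3,5-bis(benzyloxy)-4-[3,4,5-tris(benzyloxy)phenoxy]phenyl formate | O=COc3cc(OCc9ccccc9)c(Oc2cc(OCc9ccccc9)c(OCc9ccccc9)c(OCc9ccccc9)c2)c(OCc9ccccc9)c3 | intermediate (not isolated)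
13 | 3,5-bis(benzyloxy)-4-[3,4,5-tris(benzyloxy)phenoxy]phenol (rings F–E phenol) | Oc3cc(OCc9ccccc9)c(Oc2cc(OCc9ccccc9)c(OCc9ccccc9)c(OCc9ccccc9)c2)c(OCc9ccccc9)c3 | intermediate
14 | 3,4-dichlorocyclobut-3-ene-1,2-dione (squaric acid dichloride) | O=C1C(=O)C(Cl)=C1Cl | starting material
15 | 3-(benzyloxy)-4-chlorocyclobut-3-ene-1,2-dione | O=C1C(=O)C(OCc9ccccc9)=C1Cl | intermediate
16 | 3-(benzyloxy)-4-{3,5-bis(benzyloxy)-4-[3,4,5-tris(benzyloxy)phenoxy]phenoxy}cyclobut-3-ene-1,2-dione | O=C1C(=O)C(OCc9ccccc9)=C1Oc3cc(OCc9ccccc9)c(Oc2cc(OCc9ccccc9)c(OCc9ccccc9)c(OCc9ccccc9)c2)c(OCc9ccccc9)c3 | intermediate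
17 | 1-(methoxymethoxy)ethenyllithium (THF solution) | [Li]C(=C)OCOC | intermediate
18 | lithium 3-(aryloxy)-2-(benzyloxy)-1-[1-(methoxymethoxy)ethenyl]-4-oxocyclobut-2-en-1-olate, aryloxy = oxygen of 13 (racemic) | [Li+].[O-]C1(C(=C)OCOC)C(OCc9ccccc9)=C(Oc3cc(OCc9ccccc9)c(Oc2cc(OCc9ccccc9)c(OCc9ccccc9)c(OCc9ccccc9)c2)c(OCc9ccccc9)c3)C1=O | intermediate (not isolated)
19 | rac-2-(aryloxy)-3-(benzyloxy)-4-(methoxymethoxy)-4-[1-(methoxymethoxy)ethenyl]cyclobut-2-en-1-one, aryloxy = oxygen of 13 | O=C1C(Oc3cc(OCc9ccccc9)c(Oc2cc(OCc9ccccc9)c(OCc9ccccc9)c(OCc9ccccc9)c2)c(OCc9ccccc9)c3)=C(OCc9ccccc9)C1(OCOC)C(=C)OCOC | intermediate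
20 | (3Z)-2-(aryloxy)-3-(benzyloxy)-4,5-bis(methoxymethoxy)hexa-1,3,5-trien-1-one, aryloxy = oxygen of 13 (dienylketene, vinyl cis to ketene) | O=C=C(Oc3cc(OCc9ccccc9)c(Oc2cc(OCc9ccccc9)c(OCc9ccccc9)c(OCc9ccccc9)c2)c(OCc9ccccc9)c3)/C(OCc9ccccc9)=C(OCOC)\C(=C)OCOC | intermediate (not isolated)
21 | 2-(aryloxy)-3-(benzyloxy)-4,5-bis(methoxymethoxy)cyclohexa-2,4-dien-1-one, aryloxy = oxygen of 13 | O=C1CC(OCOC)=C(OCOC)C(OCc9ccccc9)=C1Oc3cc(OCc9ccccc9)c(Oc2cc(OCc9ccccc9)c(OCc9ccccc9)c(OCc9ccccc9)c2)c(OCc9ccccc9)c3 | intermediate (not isolated)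
22 | 3-(benzyloxy)-4,5-bis(methoxymethoxy)-2-{3,5-bis(benzyloxy)-4-[3,4,5-tris(benzyloxy)phenoxy]phenoxy}phenol (rings F–E–D phenol) | Oc4cc(OCOC)c(OCOC)c(OCc9ccccc9)c4Oc3cc(OCc9ccccc9)c(Oc2cc(OCc9ccccc9)c(OCc9ccccc9)c(OCc9ccccc9)c2)c(OCc9ccccc9)c3 | intermediate
23 | 3,5-bis(benzyloxy)-4-(aryloxy)benzaldehyde, aryloxy = oxygen of 22 (rings F–C aldehyde) | O=Cc5cc(OCc9ccccc9)c(Oc4cc(OCOC)c(OCOC)c(OCc9ccccc9)c4Oc3cc(OCc9ccccc9)c(Oc2cc(OCc9ccccc9)c(OCc9ccccc9)c(OCc9ccccc9)c2)c(OCc9ccccc9)c3)c(OCc9ccccc9)c5 | intermediate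
24 | formate ester of phenol 25 | O=COc5cc(OCc9ccccc9)c(Oc4cc(OCOC)c(OCOC)c(OCc9ccccc9)c4Oc3cc(OCc9ccccc9)c(Oc2cc(OCc9ccccc9)c(OCc9ccccc9)c(OCc9ccccc9)c2)c(OCc9ccccc9)c3)c(OCc9ccccc9)c5 | intermediate (not isolated)
25 | 3,5-bis(benzyloxy)-4-(aryloxy)phenol, aryloxy = oxygen of 22 (rings F–C phenol) | Oc5cc(OCc9ccccc9)c(Oc4cc(OCOC)c(OCOC)c(OCc9ccccc9)c4Oc3cc(OCc9ccccc9)c(Oc2cc(OCc9ccccc9)c(OCc9ccccc9)c(OCc9ccccc9)c2)c(OCc9ccccc9)c3)c(OCc9ccccc9)c5 | intermediate
26 | 3-(benzyloxy)-4-(aryloxy)cyclobut-3-ene-1,2-dione, aryloxy = oxygen of 25 | O=C1C(=O)C(OCc9ccccc9)=C1Oc5cc(OCc9ccccc9)c(Oc4cc(OCOC)c(OCOC)c(OCc9ccccc9)c4Oc3cc(OCc9ccccc9)c(Oc2cc(OCc9ccccc9)c(OCc9ccccc9)c(OCc9ccccc9)c2)c(OCc9ccccc9)c3)c(OCc9ccccc9)c5 | intermediate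
27 | lithium 3-(aryloxy)-2-(benzyloxy)-1-[1-(methoxymethoxy)ethenyl]-4-oxocyclobut-2-en-1-olate, aryloxy = oxygen of 25 (racemic) | [Li+].[O-]C1(C(=C)OCOC)C(OCc9ccccc9)=C(Oc5cc(OCc9ccccc9)c(Oc4cc(OCOC)c(OCOC)c(OCc9ccccc9)c4Oc3cc(OCc9ccccc9)c(Oc2cc(OCc9ccccc9)c(OCc9ccccc9)c(OCc9ccccc9)c2)c(OCc9ccccc9)c3)c(OCc9ccccc9)c5)C1=O | intermediate (not isolated)
28 | rac-2-(aryloxy)-3-(benzyloxy)-4-(methoxymethoxy)-4-[1-(methoxymethoxy)ethenyl]cyclobut-2-en-1-one, aryloxy = oxygen of 25 | O=C1C(Oc5cc(OCc9ccccc9)c(Oc4cc(OCOC)c(OCOC)c(OCc9ccccc9)c4Oc3cc(OCc9ccccc9)c(Oc2cc(OCc9ccccc9)c(OCc9ccccc9)c(OCc9ccccc9)c2)c(OCc9ccccc9)c3)c(OCc9ccccc9)c5)=C(OCc9ccccc9)C1(OCOC)C(=C)OCOC | intermediate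
29 | (3Z)-2-(aryloxy)-3-(benzyloxy)-4,5-bis(methoxymethoxy)hexa-1,3,5-trien-1-one, aryloxy = oxygen of 25 (dienylketene, vinyl cis to ketene) | O=C=C(Oc5cc(OCc9ccccc9)c(Oc4cc(OCOC)c(OCOC)c(OCc9ccccc9)c4Oc3cc(OCc9ccccc9)c(Oc2cc(OCc9ccccc9)c(OCc9ccccc9)c(OCc9ccccc9)c2)c(OCc9ccccc9)c3)c(OCc9ccccc9)c5)/C(OCc9ccccc9)=C(OCOC)\C(=C)OCOC | intermediate (not isolated)
30 | 2-(aryloxy)-3-(benzyloxy)-4,5-bis(methoxymethoxy)cyclohexa-2,4-dien-1-one, aryloxy = oxygen of 25 | O=C1CC(OCOC)=C(OCOC)C(OCc9ccccc9)=C1Oc5cc(OCc9ccccc9)c(Oc4cc(OCOC)c(OCOC)c(OCc9ccccc9)c4Oc3cc(OCc9ccccc9)c(Oc2cc(OCc9ccccc9)c(OCc9ccccc9)c(OCc9ccccc9)c2)c(OCc9ccccc9)c3)c(OCc9ccccc9)c5 | intermediate (not isolated)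
31 | 3-(benzyloxy)-4,5-bis(methoxymethoxy)-2-(aryloxy)phenol, aryloxy = oxygen of 25 (rings F–B phenol) | Oc6cc(OCOC)c(OCOC)c(OCc9ccccc9)c6Oc5cc(OCc9ccccc9)c(Oc4cc(OCOC)c(OCOC)c(OCc9ccccc9)c4Oc3cc(OCc9ccccc9)c(Oc2cc(OCc9ccccc9)c(OCc9ccccc9)c(OCc9ccccc9)c2)c(OCc9ccccc9)c3)c(OCc9ccccc9)c5 | intermediate
32 | 3,5-bis(benzyloxy)-4-(aryloxy)benzaldehyde, aryloxy = oxygen of 31 (rings F–A aldehyde) | O=Cc7cc(OCc9ccccc9)c(Oc6cc(OCOC)c(OCOC)c(OCc9ccccc9)c6Oc5cc(OCc9ccccc9)c(Oc4cc(OCOC)c(OCOC)c(OCc9ccccc9)c4Oc3cc(OCc9ccccc9)c(Oc2cc(OCc9ccccc9)c(OCc9ccccc9)c(OCc9ccccc9)c2)c(OCc9ccccc9)c3)c(OCc9ccccc9)c5)c(OCc9ccccc9)c7 | intermediate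
33 | formate ester of phenol 34 | O=COc7cc(OCc9ccccc9)c(Oc6cc(OCOC)c(OCOC)c(OCc9ccccc9)c6Oc5cc(OCc9ccccc9)c(Oc4cc(OCOC)c(OCOC)c(OCc9ccccc9)c4Oc3cc(OCc9ccccc9)c(Oc2cc(OCc9ccccc9)c(OCc9ccccc9)c(OCc9ccccc9)c2)c(OCc9ccccc9)c3)c(OCc9ccccc9)c5)c(OCc9ccccc9)c7 | intermediate (not isolated)
34 | 3,5-bis(benzyloxy)-4-(aryloxy)phenol, aryloxy = oxygen of 31 (protected hexamer: eleven benzyl and four methoxymethyl ethers) | Oc7cc(OCc9ccccc9)c(Oc6cc(OCOC)c(OCOC)c(OCc9ccccc9)c6Oc5cc(OCc9ccccc9)c(Oc4cc(OCOC)c(OCOC)c(OCc9ccccc9)c4Oc3cc(OCc9ccccc9)c(Oc2cc(OCc9ccccc9)c(OCc9ccccc9)c(OCc9ccccc9)c2)c(OCc9ccccc9)c3)c(OCc9ccccc9)c5)c(OCc9ccccc9)c7 | intermediate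
35 | undeca-O-benzyl ether of the target (34 without its four methoxymethyl groups) | Oc7cc(OCc9ccccc9)c(Oc6cc(O)c(O)c(OCc9ccccc9)c6Oc5cc(OCc9ccccc9)c(Oc4cc(O)c(O)c(OCc9ccccc9)c4Oc3cc(OCc9ccccc9)c(Oc2cc(OCc9ccccc9)c(OCc9ccccc9)c(OCc9ccccc9)c2)c(OCc9ccccc9)c3)c(OCc9ccccc9)c5)c(OCc9ccccc9)c7 | intermediate (not isolated)
36 | CNP0218077.0, hexameric fuhalol (achiral) | Oc1cc(O)c(Oc2cc(O)c(O)c(O)c2Oc2cc(O)c(Oc3cc(O)c(O)c(O)c3Oc3cc(O)c(Oc4cc(O)c(O)c(O)c4)c(O)c3)c(O)c2)c(O)c1 | target

Total step count: 20. Longest linear sequence: 15 steps (steps 1, 2, 6, 7, 9 and 11 to 20).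

**Steps most likely to fail**

Step 11 (step 16 repeats it on a larger substrate). The vinyllithium may discriminate poorly between the two carbonyl groups of the mixed squarate, or attack the aryloxy-bearing carbon with loss of aryloxide. Part of the material would then enter the ring expansion with the benzyloxy and aryloxy groups interchanged. The fallback takes the regiochemistry out of the addition. Setting out from 13 and 14, two equivalents of the phenol with iPr2NEt would give the symmetric squarate 3,4-bis{3,5-bis(benzyloxy)-4-[3,4,5-tris(benzyloxy)phenoxy]phenoxy}cyclobut-3-ene-1,2-dione F1, whose two carbonyl groups are equivalent. Addition of 17 and trapping with MOMCl as in step 11 would give rac-2,3-bis(aryloxy)-4-(methoxymethoxy)-4-[1-(methoxymethoxy)ethenyl]cyclobut-2-en-1-one F2. A vinylogous transesterification with benzyl alcohol and a catalytic amount of its lithium alkoxide (THF, −40 °C) can then take place only at C3, the β-carbon of the enone, where the better leaving aryloxide is exchanged for benzyloxide. This returns one equivalent of 13 and comes back to the route at 19.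

Step 13 (steps 6 and 18 are of the same type; step 13 is the first with a phenol that bears an ortho aryloxy group). Oxidative addition and ligand exchange may be slow at the bromide flanked by two benzyloxy groups, so that protodebromination of 7 and oxidative decay of the electron-rich phenol take over. The fallback is a metal-free addition–elimination at a fluoride. Setting out from 2, one equivalent of BCl3 at −78 °C would cleave the central, most hindered benzyl ether para to the formyl group and give 3,5-bis(benzyloxy)-4-hydroxybenzaldehyde F3. Deoxyfluorination (2-chloro-1,3-bis(2,6-diisopropylphenyl)imidazolium chloride, CsF, toluene, 110 °C) would give 3,5-bis(benzyloxy)-4-fluorobenzaldehyde F4. Phenol 22 and F4 with K2CO3 in DMSO at 110 °C would then form the ether by nucleophilic aromatic substitution para to the formyl group, coming back to the route at 23.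

Step 20. Hydrogenolysis may stall because partly debenzylated polyphenols bind to the catalyst and fall out of solution, and the freed 4,5-dihydroxy units of rings B and D may be oxidised by air during the acid stage. The fallback removes all fifteen protecting groups in one Lewis acid operation without hydrogen or metal. Setting out from 34, BCl3 with pentamethylbenzene as cation scavenger in CH2Cl2 at −78 °C, then methanol, would cleave the benzyl and methoxymethyl ethers alike and come back to the route at the target 36. This fallback makes no new compound (F0).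

The ring expansions themselves (steps 12 and 17) are not listed, because the capped C4 oxygen gives them the substitution pattern for which this rearrangement is best precedented; their risk sits in the preparation of the cyclobutenones.

## Further compounds

F1 | step 11 | 3,4-bis{3,5-bis(benzyloxy)-4-[3,4,5-tris(benzyloxy)phenoxy]phenoxy}cyclobut-3-ene-1,2-dione | O=C1C(=O)C(Oc3cc(OCc9ccccc9)c(Oc2cc(OCc9ccccc9)c(OCc9ccccc9)c(OCc9ccccc9)c2)c(OCc9ccccc9)c3)=C1Oc3cc(OCc9ccccc9)c(Oc2cc(OCc9ccccc9)c(OCc9ccccc9)c(OCc9ccccc9)c2)c(OCc9ccccc9)c3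
F2 | step 11 | rac-2,3-bis(aryloxy)-4-(methoxymethoxy)-4-[1-(methoxymethoxy)ethenyl]cyclobut-2-en-1-one, aryloxy = oxygen of 13 | O=C1C(Oc3cc(OCc9ccccc9)c(Oc2cc(OCc9ccccc9)c(OCc9ccccc9)c(OCc9ccccc9)c2)c(OCc9ccccc9)c3)=C(Oc3cc(OCc9ccccc9)c(Oc2cc(OCc9ccccc9)c(OCc9ccccc9)c(OCc9ccccc9)c2)c(OCc9ccccc9)c3)C1(OCOC)C(=C)OCOC
F3 | step 13 | 3,5-bis(benzyloxy)-4-hydroxybenzaldehyde | O=Cc1cc(OCc9ccccc9)c(O)c(OCc9ccccc9)c1
F4 | step 13 | 3,5-bis(benzyloxy)-4-fluorobenzaldehyde | O=Cc1cc(OCc9ccccc9)c(F)c(OCc9ccccc9)c1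
F0 | step 20 | none | none
A1 | direct plan | 2,3,4-tris(benzyloxy)-6-[2,4,6-tris(benzyloxy)phenoxy]phenol | Oc1c(Oc2c(OCc9ccccc9)cc(OCc9ccccc9)cc2OCc9ccccc9)cc(OCc9ccccc9)c(OCc9ccccc9)c1OCc9ccccc9
A2 | direct plan | 2,6-bis(benzyloxy)-4-bromobenzaldehyde | O=Cc1c(OCc2ccccc2)cc(Br)cc1OCc1ccccc1
A3 | direct plan | 2,3,4-tris(benzyloxy)-6-bromobenzaldehyde | O=Cc1c(Br)cc(OCc2ccccc2)c(OCc2ccccc2)c1OCc1ccccc1
A4 | direct plan | hexadeca-O-benzyl ether of the target | c9ccccc9COc1c(OCc9ccccc9)cc(Oc6c(OCc9ccccc9)cc(Oc5c(Oc4c(OCc9ccccc9)cc(Oc3c(Oc2c(OCc9ccccc9)cc(OCc9ccccc9)cc2OCc9ccccc9)cc(OCc9ccccc9)c(OCc9ccccc9)c3OCc9ccccc9)cc4OCc9ccccc9)cc(OCc9ccccc9)c(OCc9ccccc9)c5OCc9ccccc9)cc6OCc9ccccc9)cc1OCc9ccccc9
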